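**Retrosynthetic overview**
1. Sodwanone B (20) ⇐ double alcohol oxidation of diol 18; the resulting 6,7-dione tautomerises to the diosphenol.
2. 18 ⇐ diepoxy olefin 16 by the key step: the inner epoxide oxygen attacks the silyl-activated terminal epoxide (C–O bond of the oxepane), the epoxonium ion is opened by the olefin, and the cation is trapped by hydride. Oxepane ring first, cyclohexane ring second; four stereocentres set.
3. 16 ⇐ sp3–sp2 Negishi union of alkyl iodide 7 (decalin half) with diepoxy vinyl iodide 14.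
4. 7 ⇐ (+)-sclareolide 1, which supplies both carbocycles of the left half, its quaternary stereocentre and the two-carbon linker; only oxidation-level changes are needed (C3, C6, C7, C12).
5. 14 ⇐ geranyl bromide 8 + 1-(trimethylsilyl)propyne 9 by alkylation, carboalumination–iodination and Shi bis-epoxidation.

Homodrimane numbering is used for the left half: decalin C1–C10, gem-dimethyl on C4, angular methyl on C10 (β), methyl on C8, side chain C11–C12 on C9, 5α-H as in sclareolide.

Assumption: the C6 oxygen substituent of 7, 15, 16, 17 and 18 may be either epimer (this centre is erased in the last step), so it is left undefined; an engineered P450 BM3 variant that hydroxylates sclareolide at C3 is taken as an available biocatalyst.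

**Step 1**
Reactants: 1 (+)-sclareolide
Product: 2 3β-hydroxysclareolide
Conditions: engineered P450 BM3 variant (C3-selective, clarified E. coli lysate), NADP+ (cat.), phosphite dehydrogenase, Na2HPO3, air, KPi buffer pH 8.0, 25 °C
Reagents that add atoms: dioxygen O=O
Why: Enzymatic C–H hydroxylation by the P450 oxygen-rebound mechanism, in which the active site delivers oxygen to the equatorial C3–H with retention to give the 3β (3S) alcohol; this centre later becomes the C3 ketone.

**Step 2**
Reactants: 2 3β-hydroxysclareolide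
Product: 3 methyl 3β-hydroxyhomodrim-8(9)-en-12-oate
Conditions: H2SO4 (conc.), MeOH, 25 to 50 °C
Reagents that add atoms: methanol CO
Why: Acid-mediated ionisation of the tertiary lactone C8–O bond, E1 loss of the C9 proton to the thermodynamically preferred tetrasubstituted 8(9)-olefin and Fischer esterification; the neopentyl secondary 3β-alcohol does not ionise and no stereocentre is created.

**Step 3**
Reactants: 3 methyl 3β-hydroxyhomodrim-8(9)-en-12-oate
Product: 4 homodrim-8(9)-ene-3β,12-diol
Conditions: LiAlH4, THF, 0 °C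
Reagents that add atoms: none
Why: Hydride reduction of the ester to the primary alcohol; the isolated tetrasubstituted olefin and all stereocentres are untouched.

**Step 4**
Reactants: 4 homodrim-8(9)-ene-3β,12-diol
Product: 5 12-iodohomodrim-8(9)-en-3β-ol
Conditions: I2, PPh3, imidazole, CH2Cl2, 0 °C
Reagents that add atoms: iodine [I][I]
Why: Appel-type (Garegg–Samuelsson) iodination in which the unhindered primary alcohol forms the alkoxyphosphonium ion and is displaced by iodide much faster than the neopentyl secondary C3 alcohol.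

**Step 5**
Reactants: 5 12-iodohomodrim-8(9)-en-3β-ol
Product: 6 12-iodohomodrim-8(9)-ene-3,7-dione
Conditions: CrO3, 3,5-dimethylpyrazole, CH2Cl2, −20 °C
Reagents that add atoms: chromium trioxide O=[Cr](=O)=O
Why: Hexavalent-chromium oxidation with the CrO3·3,5-dimethylpyrazole complex converts the secondary alcohol into the ketone and the ring allylic C7 methylene (less hindered than C11) into the enone in one operation; no stereocentre changes.

**Step 6**
Reactants: 6 12-iodohomodrim-8(9)-ene-3,7-dione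
Product: 7 6ξ-acetoxy-12-iodohomodrim-8(9)-ene-3,7-dione
Conditions: Mn(OAc)3·2H2O, benzene–AcOH (10:1), reflux
Reagents that add atoms: manganese triacetate CC(=O)[O-].CC(=O)[O-].CC(=O)[O-].[Mn+3]
Why: α'-Acetoxylation of an enone through its trivalent-manganese enolate, a reaction that is selective for conjugated ketones over the saturated C3 ketone; the new C6 centre may be either epimer because it is erased in step 12.

**Step 7**
Reactants: 8 geranyl bromide + 9 1-(trimethylsilyl)propyne
Product: 11 (5E)-6,10-dimethylundeca-5,9-dien-1-yne, via silylated enyne 10 (not isolated)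
Conditions: 9, n-BuLi, THF, −78 °C; 8, −78 to 0 °C; then K2CO3, MeOH, 25 °C
Reagents that add atoms: none
Why: SN2 alkylation of propargylic lithiated 1-(trimethylsilyl)propyne by the allylic bromide, then methanolytic C–Si cleavage; the E olefin of the geranyl unit is retained.

**Step 8**
Reactants: 11 (5E)-6,10-dimethylundeca-5,9-dien-1-yne
Product: 13 (1E,5E)-1-iodo-2,6,10-trimethylundeca-1,5,9-triene, via alkenylalane 12 (not isolated)
Conditions: AlMe3, Cp2ZrCl2 (25 mol%), CH2Cl2, 0 to 25 °C; then I2, THF, −30 °C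
Reagents that add atoms: trimethylaluminium C[Al](C)C; iodine [I][I]
Why: Negishi zirconium-catalysed carboalumination (syn methylalumination with aluminium on the terminal carbon) followed by stereoretentive iododealumination fixes the E trisubstituted olefin that later controls the C6 configuration of the benzoxepane.

**Step 9**
Reactants: 13 (1E,5E)-1-iodo-2,6,10-trimethylundeca-1,5,9-triene
Product: 14 (2S,3S)-2-{2-[(2S)-3,3-dimethyloxiran-2-yl]ethyl}-3-[(3E)-4-iodo-3-methylbut-3-en-1-yl]-2-methyloxirane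
Conditions: L-fructose-derived Shi ketone (1,2:4,5-di-O-isopropylidene-β-L-erythro-2,3-hexodiulo-2,6-pyranose, 40 mol%), KHSO5 (as 2KHSO5·KHSO4·K2SO4), K2CO3, Bu4NHSO4, Na2B4O7/Na2EDTA buffer, MeCN–CH2(OMe)2–H2O, 0 °C
Reagents that add atoms: potassium peroxymonosulfate [K+].[O-]S(=O)(=O)OO
Why: Shi asymmetric epoxidation, in which the chiral dioxirane attacks the two electron-rich trisubstituted olefins on the same enantioface through the spiro transition state to give the (S,S) and (S) epoxides, while the iodine-deactivated olefin is left.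

**Step 10**
Reactants: 7 6ξ-acetoxy-12-iodohomodrim-8(9)-ene-3,7-dione + 14 (2S,3S)-2-{2-[(2S)-3,3-dimethyloxiran-2-yl]ethyl}-3-[(3E)-4-iodo-3-methylbut-3-en-1-yl]-2-methyloxirane
Product: 16 6ξ-acetoxy-12-{(1E)-4-[(2S,3S)-3-{2-[(2S)-3,3-dimethyloxiran-2-yl]ethyl}-3-methyloxiran-2-yl]-2-methylbut-1-en-1-yl}homodrim-8(9)-ene-3,7-dione, via alkylzinc iodide 15 (not isolated)
Conditions: 7, Zn dust, LiCl, THF, 40 °C; then 14, Pd(dppf)Cl2 (5 mol%), THF–DMA, 40 °C
Reagents that add atoms: none
Why: Negishi sp3–sp2 cross-coupling, in which zinc inserts into the primary C–I bond to give an alkylzinc iodide that tolerates ketones, the acetate and epoxides and couples under palladium catalysis with the vinyl iodide with retention of the E geometry.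

**Step 11**
Reactants: 16 6ξ-acetoxy-12-{(1E)-4-[(2S,3S)-3-{2-[(2S)-3,3-dimethyloxiran-2-yl]ethyl}-3-methyloxiran-2-yl]-2-methylbut-1-en-1-yl}homodrim-8(9)-ene-3,7-dione
Product: 18 6ξ-hydroxy-12-[(3S,5aS,6R,7R,9aS)-3-hydroxy-2,2,5a,7-tetramethyldecahydro-1-benzoxepin-6-yl]homodrim-8(9)-ene-3,7-dione, via silyl ether acetate 17 (not isolated)
Conditions: TMSOTf (2 equiv), Et3SiH (5 equiv), 2,6-di-tert-butyl-4-methylpyridine (0.2 equiv), CH2Cl2, −78 °C; then K2CO3, MeOH, argon, 0 to 25 °C
Reagents that add atoms: none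
Why: Proposed new method: a reductively terminated epoxonium–olefin cascade in which TMSOTf silylates the terminal epoxide, the inner epoxide oxygen attacks its tertiary carbon through a six-membered transition state to form the oxepane C–O bond as a bicyclic epoxonium ion, the E olefin opens this ion at the tertiary carbon with inversion through a chair (trans ring fusion, axial angular methyl, equatorial side chain), and the tertiary cyclohexyl cation is then reduced by Et3SiH from the equatorial α-face because the axial trajectory is blocked by the syn-axial angular methyl, which gives the axial C7 methyl; the methanolic K2CO3 work-up removes the silyl ether and the acetate; the closest known reactions are the TMSOTf-promoted tandem oxa-/carbacyclisation of 1,5-diepoxides ending in proton or silyl loss and the ionic hydrogenation of tertiary carbocations by silanes.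

**Step 12**
Reactants: 18 6ξ-hydroxy-12-[(3S,5aS,6R,7R,9aS)-3-hydroxy-2,2,5a,7-tetramethyldecahydro-1-benzoxepin-6-yl]homodrim-8(9)-ene-3,7-dione
Product: 20 sodwanone B, via triketone 19 (not isolated)
Conditions: DMP (3 equiv), CH2Cl2, 0 to 25 °C; then SiO2
Reagents that add atoms: none
Why: Dess–Martin oxidation of the oxepanol and of the acyloin hydroxyl; the 6,7-dione formed enolises towards C5 to the fully conjugated diosphenol, which removes the undefined C5/C6 centres and leaves the five stereocentres of the target.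

**Compound list**
1 | (+)-sclareolide, (3aR,5aS,9aS,9bR)-3a,6,6,9a-tetramethyldecahydronaphtho[2,1-b]furan-2(1H)-one | C[C@]12CCCC(C)(C)[C@@H]1CC[C@@]1(C)OC(=O)C[C@@H]12 | starting material
2 | 3β-hydroxysclareolide (equatorial OH on C3, 3S) | C[C@]12CC[C@H](O)C(C)(C)[C@@H]1CC[C@@]1(C)OC(=O)C[C@@H]12 | intermediate
3 | methyl 3β-hydroxyhomodrim-8(9)-en-12-oate | COC(=O)CC1=C(C)CC[C@H]2C(C)(C)[C@@H](O)CC[C@]12C | intermediate
4 | homodrim-8(9)-ene-3β,12-diol | OCCC1=C(C)CC[C@H]2C(C)(C)[C@@H](O)CC[C@]12C | intermediate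
5 | 12-iodohomodrim-8(9)-en-3β-ol | ICCC1=C(C)CC[C@H]2C(C)(C)[C@@H](O)CC[C@]12C | intermediate
6 | 12-iodohomodrim-8(9)-ene-3,7-dione | ICCC1=C(C)C(=O)C[C@H]2C(C)(C)C(=O)CC[C@]12C | intermediate
7 | 6ξ-acetoxy-12-iodohomodrim-8(9)-ene-3,7-dione | ICCC1=C(C)C(=O)C(OC(C)=O)[C@H]2C(C)(C)C(=O)CC[C@]12C | intermediate
8 | geranyl bromide, (2E)-1-bromo-3,7-dimethylocta-2,6-diene | BrC/C=C(\C)CCC=C(C)C | starting material
9 | 1-(trimethylsilyl)propyne | CC#C[Si](C)(C)C | starting material
10 | (5E)-6,10-dimethyl-1-(trimethylsilyl)undeca-5,9-dien-1-yne | C[Si](C)(C)C#CCC/C=C(\C)CCC=C(C)C | intermediate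
11 | (5E)-6,10-dimethylundeca-5,9-dien-1-yne | C#CCC/C=C(\C)CCC=C(C)C | intermediate
12 | dimethyl[(1E,5E)-2,6,10-trimethylundeca-1,5,9-trien-1-yl]alane | C[Al](C)/C=C(\C)CC/C=C(\C)CCC=C(C)C | intermediate
13 | (1E,5E)-1-iodo-2,6,10-trimethylundeca-1,5,9-triene | I/C=C(\C)CC/C=C(\C)CCC=C(C)C | intermediate
14 | (2S,3S)-2-{2-[(2S)-3,3-dimethyloxiran-2-yl]ethyl}-3-[(3E)-4-iodo-3-methylbut-3-en-1-yl]-2-methyloxirane | I/C=C(\C)CC[C@@H]1O[C@@]1(C)CC[C@@H]1OC1(C)C | intermediate
15 | (6ξ-acetoxy-3,7-dioxohomodrim-8(9)-en-12-yl)zinc iodide | I[Zn]CCC1=C(C)C(=O)C(OC(C)=O)[C@H]2C(C)(C)C(=O)CC[C@]12C | intermediate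
16 | 6ξ-acetoxy-12-{(1E)-4-[(2S,3S)-3-{2-[(2S)-3,3-dimethyloxiran-2-yl]ethyl}-3-methyloxiran-2-yl]-2-methylbut-1-en-1-yl}homodrim-8(9)-ene-3,7-dione | C(/CCC1=C(C)C(=O)C(OC(C)=O)[C@H]2C(C)(C)C(=O)CC[C@]12C)=C(/C)CC[C@@H]1O[C@@]1(C)CC[C@@H]1OC1(C)C | intermediate
17 | 6ξ-acetoxy-12-[(3S,5aS,6R,7R,9aS)-2,2,5a,7-tetramethyl-3-(trimethylsilyloxy)decahydro-1-benzoxepin-6-yl]homodrim-8(9)-ene-3,7-dione | CC1=C(CC[C@@H]2[C@H](C)CC[C@@H]3OC(C)(C)[C@@H](O[Si](C)(C)C)CC[C@]32C)[C@@]2(C)CCC(=O)C(C)(C)[C@@H]2C(OC(C)=O)C1=O | intermediate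
18 | 6ξ-hydroxy-12-[(3S,5aS,6R,7R,9aS)-3-hydroxy-2,2,5a,7-tetramethyldecahydro-1-benzoxepin-6-yl]homodrim-8(9)-ene-3,7-dione | CC1=C(CC[C@@H]2[C@H](C)CC[C@@H]3OC(C)(C)[C@@H](O)CC[C@]32C)[C@@]2(C)CCC(=O)C(C)(C)[C@@H]2C(O)C1=O | intermediate
19 | 12-[(5aS,6R,7R,9aS)-2,2,5a,7-tetramethyl-3-oxodecahydro-1-benzoxepin-6-yl]homodrim-8(9)-ene-3,6,7-trione | CC1=C(CC[C@@H]2[C@H](C)CC[C@@H]3OC(C)(C)C(=O)CC[C@]32C)[C@@]2(C)CCC(=O)C(C)(C)[C@@H]2C(=O)C1=O | intermediate
20 | sodwanone B, (4aR)-1-hydroxy-3,4a,8,8-tetramethyl-4-{2-[(5aS,6R,7R,9aS)-2,2,5a,7-tetramethyl-3-oxodecahydro-1-benzoxepin-6-yl]ethyl}-5,6-dihydronaphthalene-2,7(4aH,8H)-dione | CC1=C(CC[C@@H]2[C@H](C)CC[C@@H]3OC(C)(C)C(=O)CC[C@]32C)[C@@]2(C)CCC(=O)C(C)(C)C2=C(O)C1=O | target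

**Totals**
Total steps: 12. Longest linear sequence: 9 steps (1, 2, 3, 4, 5, 6, 10, 11, 12 from sclareolide); the diepoxide branch is 3 steps.

**Three steps most likely to fail**

Step 11 (the proposed new step). The risks are elimination instead of hydride capture, silane attack from the wrong face, and premature reduction of an activated epoxide. The fallback uses the established elimination-terminated cascade. It sets out from 16: TMSOTf with 2 equiv of 2,6-di-tert-butyl-4-methylpyridine in CH2Cl2 at −78 °C gives a mixture of the exocyclic olefin, 6ξ-acetoxy-12-[(3S,5aS,6R,9aS)-2,2,5a-trimethyl-7-methylidene-3-(trimethylsilyloxy)decahydro-1-benzoxepin-6-yl]homodrim-8(9)-ene-3,7-dione F4, and the endocyclic olefin, 6ξ-acetoxy-12-[(3S,5aS,6R,9aS)-2,2,5a,7-tetramethyl-3-(trimethylsilyloxy)-2,3,4,5,5a,6,9,9a-octahydro-1-benzoxepin-6-yl]homodrim-8(9)-ene-3,7-dione F5. Hydrogenation of the mixture (H2, Pd/C, EtOAc) adds hydrogen from the face opposite the angular methyl and leaves the tetrasubstituted enone, which returns to the route at 17; K2CO3/MeOH then gives 18.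

Step 5. The chromium oxidation may attack C11 next to the iodide or degrade the homoallylic iodide. The fallback moves the iodination behind the oxidation. It sets out from 4: selective acetylation of the primary hydroxyl (AcCl, 2,4,6-collidine, CH2Cl2, −78 °C) gives 3β-hydroxyhomodrim-8(9)-en-12-yl acetate F1. The same CrO3·3,5-dimethylpyrazole oxidation, now on an ester-protected substrate, gives 3,7-dioxohomodrim-8(9)-en-12-yl acetate F2. K2CO3/MeOH liberates 12-hydroxyhomodrim-8(9)-ene-3,7-dione F3, and I2/PPh3/imidazole returns to the route at 6.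

Step 10. Zinc insertion next to an α-acetoxy enone and coupling of a hindered trisubstituted vinyl iodide may be slow or give protodezincation. The fallback avoids the preformed organozinc: a nickel-catalysed reductive cross-electrophile coupling (NiBr2·glyme, 4,4'-di-tert-butyl-2,2'-bipyridine, Mn powder, NaI, DMA, 25 °C) generates the C12 radical at nickel. It sets out from 7 and 14 and returns to the route at 16 without any new isolated compound.

**Further compounds**
F1 | step 5 | 3β-hydroxyhomodrim-8(9)-en-12-yl acetate | CC(=O)OCCC1=C(C)CC[C@H]2C(C)(C)[C@@H](O)CC[C@]12C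
F2 | step 5 | 3,7-dioxohomodrim-8(9)-en-12-yl acetate | CC(=O)OCCC1=C(C)C(=O)C[C@H]2C(C)(C)C(=O)CC[C@]12C
F3 | step 5 | 12-hydroxyhomodrim-8(9)-ene-3,7-dione | OCCC1=C(C)C(=O)C[C@H]2C(C)(C)C(=O)CC[C@]12C
F0 | step 10 | none | none
F4 | step 11 | 6ξ-acetoxy-12-[(3S,5aS,6R,9aS)-2,2,5a-trimethyl-7-methylidene-3-(trimethylsilyloxy)decahydro-1-benzoxepin-6-yl]homodrim-8(9)-ene-3,7-dione | CC1=C(CC[C@@H]2C(=C)CC[C@@H]3OC(C)(C)[C@@H](O[Si](C)(C)C)CC[C@]32C)[C@@]2(C)CCC(=O)C(C)(C)[C@@H]2C(OC(C)=O)C1=O
F5 | step 11 | 6ξ-acetoxy-12-[(3S,5aS,6R,9aS)-2,2,5a,7-tetramethyl-3-(trimethylsilyloxy)-2,3,4,5,5a,6,9,9a-octahydro-1-benzoxepin-6-yl]homodrim-8(9)-ene-3,7-dione | CC1=C(CC[C@@H]2C(C)=CC[C@@H]3OC(C)(C)[C@@H](O[Si](C)(C)C)CC[C@]32C)[C@@]2(C)CCC(=O)C(C)(C)[C@@H]2C(OC(C)=O)C1=O
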